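Late in the simulated runs product stands still: by 120 min the south-west run holds 50.3%, while the north-east run, with twice the protic impurity, holds 14.2%. Partner differs there too, but the north run at 8 equiv holds 49.2%, so we read the lower plateau as the work of protic impurity: the proposed quench to quenched substrate takes starting material by a second route. We must decide whether extra free catalyst is worth charging to the new flask.

in all of them: starting material 20 mM; free catalyst 2 mol%
- south-west: partner 2 equiv; protic impurity 10 mM; run made earlier
- north: partner 8 equiv; protic impurity 10 mM; run made earlier
- north-east: partner 4 equiv; protic impurity 20 mM; run made earlier
- flask: partner 4.00 equiv; protic impurity 10.0 mM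

| south-west: time / min | south-west: product / % | north: time / min | north: product / % | north-east: time / min | north-east: product / % |
|---|---|---|---|---|---|
| 10.0 | 8.4 | 10.0 | 8.3 | 10.0 | 6.7 |
| 20.0 | 16.9 | 30.0 | 25.4 | 20.0 | 12.3 |
| 30.0 | 25.3 | 60.0 | 45.8 | 30.0 | 13.4 |
| 60.0 | 44.9 | 80.0 | 50.5 | 60.0 | 14.6 |
| 120 | 50.3 | 120 | 49.2 | 120 | 14.2 |

(scatter of a reading: 0.5 percentage points)

* factor on the rate of making product when 5.0% of the starting material are converted if free catalyst is charged twice over
* factor on the rate when 5.0% of the starting material are converted if free catalyst is charged at 20 mol% instead

- steps that have been proposed: starting material + free catalyst -> catalyst intermediate A; catalyst intermediate A -> catalyst intermediate B; partner + catalyst intermediate B <-> catalyst intermediate C; catalyst intermediate C -> catalyst intermediate D; catalyst intermediate D -> free catalyst + product; starting material + protic impurity -> quenched substrate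
- no earlier run changes the charge of free catalyst; that part of a forecast is a guess

Call 5.0% conversion the mark. The south-west run and the north run agree early (25.3% and 25.4% at 30.0 min), so we take one steady rate for the new flask, and from it the time of one catalytic cycle:

v = 0.169 mM/min

τ = catalyst charged / v = 2.37 min

The north-east plateau is worth this much steady running, which we take as the life of starting material in that run:

17.3 min

That gives a mean loss, which we scale to the new flask's impurity:

0.578 mM/min

A second-order loss starts above its mean, so we take this as a rough, late estimate of the time to the mark:

1.73 min

We carry θ, the time to the mark over the time of one catalytic cycle: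

θ = 0.730

By this estimate the mark comes before one cycle ends, so we expect a first-pass rate there, not v. At 20 mol%, the catalyst charged, 4.00 mM, also exceeds the 1.00 mM of starting material that makes the mark, so binding to free catalyst can carry the flask past it sooner. We would leave the charge at 2 mol%, and we do not expect the rate at the mark to follow the charge.

The forecast differs: 2 (1.8 to 2.1) and 9.5 (7 to 10.8), holding that “the rate should scale with total catalyst”.

The flask gives 1.15 and 0.287.

    starting material + free catalyst → catalyst intermediate A (k = 6.80 /M/s)
    catalyst intermediate A → catalyst intermediate B (k = 0.0110 /s)
    partner + catalyst intermediate B ⇌ catalyst intermediate C (K = 1100 /M, k = 26.0 /M/s)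
    catalyst intermediate C → catalyst intermediate D (k = 0.0350 /s)
    catalyst intermediate D → free catalyst + product (k = 3.00 /s)
    starting material + protic impurity → quenched substrate (k = 0.430 /M/s)

The flask reaches the mark at 0.149 min, so θ is 0.0629, and its rate there, 1.53 mM/h, is 0.151 of v. The largest single effect on that rate is the quench step. The simulated run without it gives 7.33 times the rate at the mark, and the apparent order in free catalyst goes from 0.44 to 1.0.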